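## The problem

The target 18 is a cyclobutane whose ring carbons carry, in alternation, a 2,4-dihydroxybenzoyl group (C1 and C3) and a phenyl group (C2 and C4). Every pair of neighbours is trans, so both acyl groups lie on one face and both phenyl groups on the other. The compound is meso, so only relative configuration has to be controlled, and all stereodescriptors below are relative. The four stereocentres are not equivalent. C1 and C3 are α to a carbonyl group and can be equilibrated, and the all-trans arrangement is the thermodynamic one. C2 and C4 are fixed once made, so the cis relation of the two phenyl groups across the ring must be set kinetically and cannot be repaired later. That relation can be controlled from C1 and C3: a group that enters at C4 anti to two carbonyl substituents on the same face ends up cis to the C2 phenyl. The fragile elements are the resorcinol hydroxyls, which are carried as methyl ethers, and the 1,3-diacylcyclobutane itself. Its ketone enolate can open the strained ring by β-cleavage to an enone, so the aryl ketones should arrive late and meet no strong base. The feature that makes the plan possible is that C4 lies between the two acyl-bearing carbons. At the ester oxidation level C1–C2–C3 is a 3-phenylglutarate whose two α-carbons can both be made electrophilic, so a one-carbon dinucleophile can become C4 and close the ring.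

## Retrosynthesis

**18 from 17.** The four aryl O–CH3 bonds are cut last. Methyl ethers are the only phenol protection that survives the Friedel–Crafts acylation and all earlier steps, and their Lewis-acid cleavage exposes the ketones to no base. Compound 17 has the full skeleton and configuration of 18.

**17 from 14 and 15.** The two aryl–C(=O) bonds are cut, leading to the symmetrical diacid 14 (via its dichloride 16) and two molecules of 1,3-dimethoxybenzene 15. This is preferred to adding an aryl metal to an acid derivative because 15 is acylated at C4 with high regioselectivity and both ketones form in one operation. The forward reaction must be faster than acylation of the neighbouring phenyl rings; the trans relation of each acyl chloride to both of them ensures this. Diacid 14 comes from diester 13 by hydrolysis.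

**13 from 12 (from 10 and 11).** The C4–phenyl bond is cut, giving a carboxyl group at C4, activated as the N-hydroxyphthalimide ester 12 made from acid 10 and 11. A decarboxylative arylation is chosen because a carboxyl at C4 is exactly what a malonate leaves behind, and because the C4 radical is flanked by two esters on one face, which should steer the phenyl to the other. Compound 10 carries one phenyl group and three carboxyl functions, two of them equivalent. The forward step must deliver the aryl group selectively to one face and must tolerate methyl esters.

**10 from 8.** One C4–CO2 bond and the two tert-butyl groups are removed in the retrosynthetic sense, via diacid 9. The tert-butyl/methyl ester pairing is what allows the malonate carboxyls to be released selectively by acid and one of them to be lost on heating.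

**8 from 4 and 5 (key disconnection).** The C4–C1 and C4–C3 bonds are cut, giving dibromo diester 4 and di-tert-butyl malonate 5. Cutting the ring into two two-carbon halves would give no control over which ends join or over the phenyl/phenyl relation. The [3+1] cut starts from a symmetrical three-carbon chain, so the 1,3-placement of the acyl carbons is fixed by constitution. Both precursors are acyclic and carry no stereochemical information that matters. The forward reaction must achieve C-alkylation and four-membered ring closure in preference to elimination.

**4 from 1.** The two C–Br bonds are cut. Hell–Volhard–Zelinsky bromination of 3-phenylglutaric acid 1 with a methanol quench gives 4 in one operation. No stereocontrol is needed because both centres are inverted and then equilibrated.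

## Roads not taken

**Alternative 1:** The cut is at the two aryl–C(=O) bonds, with the four-membered ring purchased. Cyclobutane-1,2,3,4-tetracarboxylic dianhydride A1 would be opened twice by 15 under AlCl3 to give diaroyl diacid A2. The two remaining carboxyl groups would then be exchanged for phenyl by decarboxylative arylation.

- Merits: the ring and all four exocyclic carbons come in one commercial compound, both ketones form in one step, and on paper this is the shortest route (about five steps).
- Weak point, constitution: after the first opening nothing distinguishes the two carbonyls of the second anhydride, so the head-to-head isomer A3 should form beside A2 in similar amount.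
- Weak point, configuration: the cis,trans,cis ring of A1 places the two aroyl groups of A2 on opposite faces. Each carboxyl-bearing carbon is then flanked by one aroyl group above and one below, the radical formed there has no facial bias, and the phenyl/phenyl relation is left to chance. Bringing the aroyl groups to one face first would need an epimerisation with no thermodynamic drive on a base-labile 1,3-diacylcyclobutane.
- Weak point, arylation: two radical arylations are needed in place of one.
- Comparison: in step count and in buying the ring this road is better. The chosen plan sets against it an unambiguous constitution, two esters on one face before a single arylation, and ketones that appear only at the end.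

**Alternative 2:** The cut runs through both resorcinol rings. Bis-ynone A4 would react with two equivalents of diene A5 by [4+2] cycloaddition; loss of methanol and of the silyl group would give A6.

- Merits: the oxygenation pattern is fixed by the polarity of the diene, the ortho hydroxyl is formed free, and no Lewis-acid acylation is needed.
- Weak points: it disconnects the part of the molecule that can be bought (15) and leaves the real problem, the all-trans diphenylcyclobutane core, unsolved. A4 would have to be made from a diacid such as 14 through an amide and an ethynyl addition, so this road contains the chosen route up to 14 and then needs more steps. A4 holds two ynones next to enolisable ring carbons in a ring prone to β-cleavage, and A6 still needs a demethylation.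
- Comparison: it is better only in the regiochemical certainty of the arene and in avoiding AlCl3, and the acylation of 15 is itself regioselective. The chosen plan is shorter by about three steps.

**Alternative 3:** The cut is at both C–phenyl bonds. The trans amide ester A7 would be arylated twice under palladium diacetate catalysis with a silver carboxylate and the aryl iodide, the quinolin-8-yl amide directing palladation to the two C–H bonds cis to it, to give A8.

- Merits: this is probably the shortest entry to a 2,4-diphenylcyclobutane-1,3-dicarbonyl compound. The directing group delivers both phenyl groups to its own face, so their cis relation follows from the mechanism, arguably more reliably than from a radical capture. The ester is already trans to both phenyls, and the reaction class is established on cyclobutane carboxamides.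
- Weak points: in A8 the amide carbon is cis to both phenyl groups. It must be epimerised, and the robust secondary anilide must be cleaved in a congested position, which normally needs N-activation first. The two carbonyl groups, which the target needs identical, stay differentiated throughout, so the end-game cannot be run twofold. The second arylation is the more hindered one, and silver is used stoichiometrically.
- Comparison: in brevity and in the precedent for its key step this road equals or surpasses the chosen plan. The chosen plan offers cheap reagents, no auxiliary to attach, epimerise and remove, symmetrical intermediates, and thermodynamic control of the ester centres. Its price is a less secure ring closure.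

Key step: step 2

## Route

Locants in compound names follow nomenclature; in the discussion C1–C4 are the ring carbons of 18 as defined above, C4 being the carbon supplied by the malonate.

Step 1
Reactants: 1 3-phenylpentanedioic acid (3-phenylglutaric acid)
Product: 4 dimethyl 2,4-dibromo-3-phenylpentanedioate (mixture of diastereomers), via 3-phenylpentanedioyl dibromide 2 (not isolated), via 2,4-dibromo-3-phenylpentanedioyl dibromide 3 (not isolated)
Conditions: PBr3 (0.7 equiv), Br2 (2.3 equiv), 80 °C, dark; then MeOH, 0 → 25 °C
Reagents that add atoms: bromine, BrBr; methanol, CO
Why: Hell–Volhard–Zelinsky bromination: PBr3 converts both carboxyl groups into acyl bromides, whose enols are brominated at the two α-carbons only, and methanolysis gives the diester. The new C–Br centres form without control, which is immaterial because both are inverted and then equilibrated in step 2.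

Step 2
Reactants: 4 dimethyl 2,4-dibromo-3-phenylpentanedioate; 5 di-tert-butyl malonate
Product: 8 1,1-di-tert-butyl 2,4-dimethyl 3-phenylcyclobutane-1,1,2,4-tetracarboxylate (both methyl esters trans to phenyl; meso), via open-chain bromo tetraester 6 (not isolated), via cyclobutane tetraester epimer mixture 7 (not isolated)
Conditions: Cs2CO3 (2.5 equiv), DMF (0.05 M), 0 → 40 °C; aqueous work-up; crude product, NaOMe (0.3 equiv), MeOH, 25 °C
Reagents that add atoms: none
Why: Carbonate deprotonates 5 reversibly, and the malonate carbanion displaces one bromide of 4 by SN2 at an α-bromo ester carbon, a position activated for substitution by the adjacent carbonyl, to give 6. In 6 the malonate C–H is by far the most acidic site, so the second deprotonation occurs there and the tertiary carbanion displaces the remaining bromide in a 4-exo-tet closure, forming the C4–C1 and C4–C3 bonds of the ring (7). The closest known reaction type is the dialkylation of malonates with 1,3-dihalides to cyclobutane-1,1-dicarboxylates; the double displacement of 2,4-dibromoglutarates by primary amines to azetidine-2,4-dicarboxylates shows that both α-bromo ester carbons of such a chain accept one bridging nucleophile. Each substitution inverts its carbon, but 4 is a mixture, so 7 forms as a mixture of epimers at the two ester-bearing carbons; catalytic methoxide then equilibrates these enolisable centres, and since the malonate carbon carries two identical esters the only bias comes from the phenyl group, which places both methyl esters trans to it (all pseudo-equatorial), so the two stereocentres are set under thermodynamic control. The step needs C-alkylation and ring closure to win over dehydrobromination, over enolisation of the bromo ester followed by 3-exo-tet closure to a bromocyclopropane, and over O-alkylation to a six-membered ketene acetal. This is secured by keeping the only bases weak: malonate anion and carbonate lie several pKa units below what is needed to enolise an α-bromo ester, so the carbanion sits on the malonate carbon, while the α-carbonyl activation of both electrophilic carbons, a dipolar aprotic solvent and dilution favour substitution and closure over a second intermolecular alkylation. tert-Butyl esters neither transesterify nor cleave under methoxide, so the two ester sets remain distinguishable.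

Step 3
Reactants: 8 1,1-di-tert-butyl 2,4-dimethyl 3-phenylcyclobutane-1,1,2,4-tetracarboxylate
Product: 10 2,4-bis(methoxycarbonyl)-3-phenylcyclobutane-1-carboxylic acid (methyl esters trans to phenyl; mixture of C1 epimers), via geminal diacid 9 (not isolated)
Conditions: TFA, CH2Cl2, 25 °C; evaporate; DMSO, 130 °C
Reagents that add atoms: none
Why: Acidolysis of the tert-butyl esters (loss of isobutene) leaves the methyl esters untouched, and the resulting malonic acid loses CO2 through its cyclic six-membered transition state on heating. The configuration created at the decarboxylated carbon is of no consequence because that carbon becomes a radical in step 5.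

Step 4
Reactants: 10 2,4-bis(methoxycarbonyl)-3-phenylcyclobutane-1-carboxylic acid; 11 N-hydroxyphthalimide
Product: 12 1-(1,3-dioxoisoindolin-2-yl) 2,4-dimethyl 3-phenylcyclobutane-1,2,4-tricarboxylate (methyl esters trans to phenyl; mixture of C1 epimers)
Conditions: N,N'-diisopropylcarbodiimide, DMAP (10 mol %), CH2Cl2, 25 °C
Reagents that add atoms: none
Why: Carbodiimide (Steglich-type) esterification of the only free acid with 11 gives the redox-active ester; the methyl esters are inert.

Step 5
Reactants: 12 1-(1,3-dioxoisoindolin-2-yl) 2,4-dimethyl 3-phenylcyclobutane-1,2,4-tricarboxylate
Product: 13 dimethyl (1α,2β,3α,4β)-2,4-diphenylcyclobutane-1,3-dicarboxylate (all-trans; meso)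
Conditions: PhMgBr, ZnCl2, LiCl, THF, 0 °C (gives PhZnCl·LiCl, 3 equiv); NiCl2·glyme (20 mol %), 4,4'-di-tert-butyl-2,2'-bipyridine (40 mol %), THF/DMF, 25 °C
Reagents that add atoms: phenylzinc chloride, Cl[Zn]c1ccccc1 (made in the flask from phenylmagnesium bromide, Br[Mg]c1ccccc1, and ZnCl2)
Why: Nickel-catalysed decarboxylative Negishi-type arylation of a redox-active ester: electron transfer from a low-valent (monovalent) arylnickel species fragments 12 into CO2, phthalimide anion and a secondary cyclobutyl radical, which recombines with nickel and is arylated by reductive elimination from trivalent nickel. The radical carbon is flanked by two ester-bearing carbons whose esters occupy the same face, so the aryl group should enter at the opposite, pseudo-equatorial position, cis to the existing phenyl. Methyl esters tolerate the arylzinc reagent.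

Step 6
Reactants: 13 dimethyl (1α,2β,3α,4β)-2,4-diphenylcyclobutane-1,3-dicarboxylate
Product: 14 (1α,2β,3α,4β)-2,4-diphenylcyclobutane-1,3-dicarboxylic acid (ε-truxillic acid)
Conditions: NaOMe, MeOH, 50 °C; then NaOH, H2O, 65 °C; HCl
Reagents that add atoms: sodium hydroxide, [Na+].[OH-]
Why: Methoxide first equilibrates any ester that is cis to a phenyl group to the all-trans diester, then hydroxide saponifies both esters (acyl–oxygen cleavage). The dicarboxylate is configurationally stable.

Step 7
Reactants: 14 (1α,2β,3α,4β)-2,4-diphenylcyclobutane-1,3-dicarboxylic acid; 15 1,3-dimethoxybenzene
Product: 17 [(1α,2β,3α,4β)-2,4-diphenylcyclobutane-1,3-diyl]bis[(2,4-dimethoxyphenyl)methanone], via diacid dichloride 16 (not isolated)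
Conditions: (COCl)2, DMF (cat.), CH2Cl2, 25 °C; evaporate; 15 (5 equiv), AlCl3 (2.4 equiv), CH2Cl2, 0 °C
Reagents that add atoms: none
Why: Friedel–Crafts acylation: the acyl chloride–AlCl3 complex attacks 15 at C4, para to one methoxy group and ortho to the other, the position activated by both and less hindered than C2. Each acyl chloride is trans to both neighbouring phenyl groups, so cyclisation onto them would require a trans-fused bicyclo[3.2.0] ketone and cannot compete with the excess of activated arene; any enolisation returns the thermodynamic all-trans ketone.

Step 8
Reactants: 17 [(1α,2β,3α,4β)-2,4-diphenylcyclobutane-1,3-diyl]bis[(2,4-dimethoxyphenyl)methanone]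
Product: 18 [(1α,2β,3α,4β)-2,4-diphenylcyclobutane-1,3-diyl]bis[(2,4-dihydroxyphenyl)methanone] (CNP0398987.1)
Conditions: BBr3 (8 equiv), CH2Cl2, −78 → 25 °C; then H2O
Reagents that add atoms: none
Why: Lewis-acid cleavage of all four aryl methyl ethers (complexation of boron to oxygen, then SN2 attack of bromide on the methyl group). The medium is acidic throughout, so the base-labile 1,3-diacylcyclobutane never meets an enolate-forming reagent, and the all-trans configuration is the thermodynamic one.

## Compound list

1 | 3-phenylpentanedioic acid (3-phenylglutaric acid) | OC(=O)CC(CC(=O)O)c1ccccc1 | starting material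
2 | 3-phenylpentanedioyl dibromide | O=C(Br)CC(CC(=O)Br)c1ccccc1 | intermediate (not isolated)
3 | 2,4-dibromo-3-phenylpentanedioyl dibromide (diastereomer mixture) | O=C(Br)C(Br)C(c1ccccc1)C(Br)C(=O)Br | intermediate (not isolated)
4 | dimethyl 2,4-dibromo-3-phenylpentanedioate (diastereomer mixture) | COC(=O)C(Br)C(c1ccccc1)C(Br)C(=O)OC | intermediate
5 | di-tert-butyl malonate | CC(C)(C)OC(=O)CC(=O)OC(C)(C)C | starting material
6 | 1,1-di-tert-butyl 2,4-dimethyl 4-bromo-3-phenylbutane-1,1,2,4-tetracarboxylate (diastereomer mixture) | CC(C)(C)OC(=O)C(C(=O)OC(C)(C)C)C(C(=O)OC)C(c1ccccc1)C(Br)C(=O)OC | intermediate (not isolated)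
7 | 1,1-di-tert-butyl 2,4-dimethyl 3-phenylcyclobutane-1,1,2,4-tetracarboxylate, mixture of epimers at C2 and C4 | CC(C)(C)OC(=O)C1(C(=O)OC(C)(C)C)C(C(=O)OC)C(c2ccccc2)C1C(=O)OC | intermediate (not isolated)
8 | 1,1-di-tert-butyl 2,4-dimethyl 3-phenylcyclobutane-1,1,2,4-tetracarboxylate, methyl esters cis to each other and trans to phenyl (meso) | CC(C)(C)OC(=O)C1(C(=O)OC(C)(C)C)[C@@H](C(=O)OC)[C@H](c2ccccc2)[C@H]1C(=O)OC | intermediate
9 | 2,4-bis(methoxycarbonyl)-3-phenylcyclobutane-1,1-dicarboxylic acid, methyl esters trans to phenyl | OC(=O)C1(C(=O)O)[C@@H](C(=O)OC)[C@H](c2ccccc2)[C@H]1C(=O)OC | intermediate (not isolated)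
10 | 2,4-bis(methoxycarbonyl)-3-phenylcyclobutane-1-carboxylic acid, methyl esters trans to phenyl, both C1 epimers | OC(=O)C1[C@@H](C(=O)OC)[C@H](c2ccccc2)[C@H]1C(=O)OC | intermediate
11 | N-hydroxyphthalimide | O=C1c2ccccc2C(=O)N1O | starting material
12 | 1-(1,3-dioxoisoindolin-2-yl) 2,4-dimethyl 3-phenylcyclobutane-1,2,4-tricarboxylate, methyl esters trans to phenyl, both C1 epimers | O=C(ON1C(=O)c2ccccc2C1=O)C1[C@@H](C(=O)OC)[C@H](c2ccccc2)[C@H]1C(=O)OC | intermediate
13 | dimethyl (1α,2β,3α,4β)-2,4-diphenylcyclobutane-1,3-dicarboxylate (all-trans, meso) | COC(=O)[C@H]1[C@H](c2ccccc2)[C@@H](C(=O)OC)[C@@H]1c1ccccc1 | intermediate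
14 | (1α,2β,3α,4β)-2,4-diphenylcyclobutane-1,3-dicarboxylic acid (ε-truxillic acid) | OC(=O)[C@H]1[C@H](c2ccccc2)[C@@H](C(=O)O)[C@@H]1c1ccccc1 | intermediate
15 | 1,3-dimethoxybenzene | COc1cccc(OC)c1 | starting material
16 | (1α,2β,3α,4β)-2,4-diphenylcyclobutane-1,3-dicarbonyl dichloride | O=C(Cl)[C@H]1[C@H](c2ccccc2)[C@@H](C(Cl)=O)[C@@H]1c1ccccc1 | intermediate (not isolated)
17 | [(1α,2β,3α,4β)-2,4-diphenylcyclobutane-1,3-diyl]bis[(2,4-dimethoxyphenyl)methanone] | O=C(c1ccc(OC)cc1OC)[C@H]1[C@H](c2ccccc2)[C@@H](C(=O)c2ccc(OC)cc2OC)[C@@H]1c1ccccc1 | intermediate
18 | [(1α,2β,3α,4β)-2,4-diphenylcyclobutane-1,3-diyl]bis[(2,4-dihydroxyphenyl)methanone] (CNP0398987.1) | O=C(c1ccc(O)cc1O)[C@H]1[C@H](c2ccccc2)[C@@H](C(=O)c2ccc(O)cc2O)[C@@H]1c1ccccc1 | target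

## Step count and risks

Total step count: 8. Longest linear sequence: 8 steps (1 to 18).

The key step, step 2, is the least certain.
- What may go wrong: the first, intermolecular substitution takes place at a β-branched secondary carbon and may be slow enough for dehydrobromination towards a 3-phenylglutaconate to take over. In the second stage the slow 4-exo-tet closure may lose to enolisation of the bromo ester with three-membered ring closure, to O-alkylation, or to a second intermolecular alkylation.
- Fallback: it sets out from 1, avoids the dibromide altogether, and returns at 7. Fischer esterification of 1 (MeOH, H2SO4) should give dimethyl 3-phenylpentanedioate F1. Its mono-enolate (LiN(iPr)2, 1.05 equiv, THF, −78 °C) is brominated with N-bromosuccinimide to dimethyl 2-bromo-3-phenylpentanedioate F2. The sodium salt of 5 (NaH, DMF) displaces the single bromide to give 1,1-di-tert-butyl 2,4-dimethyl 3-phenylbutane-1,1,2,4-tetracarboxylate F3. The ring is then closed by intramolecular oxidative coupling of the dianion (LiN(iPr)2, 2.2 equiv, THF, −78 °C, then I2), in which the ester enolate is iodinated and the malonate carbanion already present displaces iodide with no external base left. This gives 7, which is equilibrated with methoxide to 8 as in step 2.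

Step 5 is the second concern.
- What may go wrong: capture of a secondary cyclobutyl radical flanked by two substituted ring carbons may be slow, so that hydrogen abstraction (net reduction) and attack of the arylzinc reagent on the activated ester compete. Erosion of facial selectivity is the lesser worry, but it would be irreversible.
- Fallback: it sets out from 10, skips 12, and returns at 13. The free acid is coupled with iodobenzene by photoredox–nickel dual catalysis (Ir[dF(CF3)ppy]2(dtbbpy)PF6, NiCl2·glyme, 4,4'-di-tert-butyl-2,2'-bipyridine, Cs2CO3, DMF, blue light). The radical is then made by oxidation of the carboxylate, the aryl partner is an electrophile, and no organometallic reagent or activated ester is present. No new compound arises.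

Step 7 may suffer from incomplete twofold acylation, since each acyl chloride sits between two phenyl-bearing carbons, and from decarbonylation of the hindered acylium ion. Partial loss of the ortho methyl ethers under AlCl3 is harmless because step 8 removes them anyway.
- Fallback: it sets out from 14 and returns at 17 with reversed polarity. The diacid is converted with 1,1'-carbonyldiimidazole and N,O-dimethylhydroxylamine hydrochloride into (1α,2β,3α,4β)-N1,N3-dimethoxy-N1,N3-dimethyl-2,4-diphenylcyclobutane-1,3-dicarboxamide F4. Commercial 2,4-dimethoxyphenylmagnesium bromide (THF, 0 °C) then adds once to each amide, the chelated tetrahedral intermediate preventing over-addition.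

Step 1 may give incomplete second bromination, or bromination at the benzylic C3–H or on the ring, if radical or Lewis-acid pathways intervene.
- Fallback: it sets out from 1 and returns at 4. The diester F1 described above is converted with LiN(iPr)2 (2.2 equiv) and Me3SiCl into the bis(silyl ketene acetal) 1,5-dimethoxy-3-phenyl-1,5-bis(trimethylsilyloxy)penta-1,4-diene F5, which is brominated at both α-carbons with N-bromosuccinimide (THF, −78 °C). The electrophile can then reach only the enol carbons.

## Further compounds

F1 | step 2 | dimethyl 3-phenylpentanedioate | COC(=O)CC(CC(=O)OC)c1ccccc1
F2 | step 2 | dimethyl 2-bromo-3-phenylpentanedioate (diastereomer mixture) | COC(=O)CC(c1ccccc1)C(Br)C(=O)OC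
F3 | step 2 | 1,1-di-tert-butyl 2,4-dimethyl 3-phenylbutane-1,1,2,4-tetracarboxylate (diastereomer mixture) | CC(C)(C)OC(=O)C(C(=O)OC(C)(C)C)C(C(=O)OC)C(c1ccccc1)CC(=O)OC
F0 | step 5 | none | none
F4 | step 7 | (1α,2β,3α,4β)-N1,N3-dimethoxy-N1,N3-dimethyl-2,4-diphenylcyclobutane-1,3-dicarboxamide | CON(C)C(=O)[C@H]1[C@H](c2ccccc2)[C@@H](C(=O)N(C)OC)[C@@H]1c1ccccc1
F5 | step 1 | 1,5-dimethoxy-3-phenyl-1,5-bis(trimethylsilyloxy)penta-1,4-diene | COC(=CC(C=C(OC)O[Si](C)(C)C)c1ccccc1)O[Si](C)(C)C
A1 | alternative 1 | cyclobutane-1,2,3,4-tetracarboxylic dianhydride (cis,trans,cis) | O=C1OC(=O)[C@H]2[C@@H]1[C@@H]1C(=O)OC(=O)[C@@H]12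
A2 | alternative 1 | 2,4-bis(2,4-dimethoxybenzoyl)cyclobutane-1,3-dicarboxylic acid (cis,trans,cis) | O=C(c1ccc(OC)cc1OC)[C@H]1[C@@H](C(=O)O)[C@H](C(=O)c2ccc(OC)cc2OC)[C@@H]1C(=O)O
A3 | alternative 1 | 3,4-bis(2,4-dimethoxybenzoyl)cyclobutane-1,2-dicarboxylic acid (cis,trans,cis; head-to-head isomer) | O=C(c1ccc(OC)cc1OC)[C@H]1[C@@H](C(=O)O)[C@H](C(=O)O)[C@@H]1C(=O)c1ccc(OC)cc1OC
A4 | alternative 2 | all-trans 1,3-bis(prop-2-ynoyl)-2,4-diphenylcyclobutane | C#CC(=O)[C@H]1[C@H](c2ccccc2)[C@@H](C(=O)C#C)[C@@H]1c1ccccc1
A5 | alternative 2 | 1,3-dimethoxy-1-(trimethylsilyloxy)buta-1,3-diene | C=C(OC)C=C(OC)O[Si](C)(C)C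
A6 | alternative 2 | all-trans 1,3-bis(2-hydroxy-4-methoxybenzoyl)-2,4-diphenylcyclobutane | O=C(c1ccc(OC)cc1O)[C@H]1[C@H](c2ccccc2)[C@@H](C(=O)c2ccc(OC)cc2O)[C@@H]1c1ccccc1
A7 | alternative 3 | methyl trans-3-(quinolin-8-ylcarbamoyl)cyclobutane-1-carboxylate | COC(=O)[C@H]1C[C@H](C(=O)Nc2cccc3cccnc23)C1
A8 | alternative 3 | methyl 2,4-diphenyl-3-(quinolin-8-ylcarbamoyl)cyclobutane-1-carboxylate, phenyls cis to the amide and trans to the ester | COC(=O)[C@H]1[C@H](c2ccccc2)[C@H](C(=O)Nc2cccc3cccnc23)[C@@H]1c1ccccc1
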